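**Plan**

1. Numbering of the core (iridane style): ring C-5 to C-9, methyl C-10 on C-8, ring CH2O = C-1 on C-9, side-chain CH = C-4 on C-5 with the acyloxy arm C-3 and the free arm C-11. The retrosynthesis first masks each formyl(oxoethyl)hexenoyl unit as a cis-cyclopentane-1,2-diol (NaIO4 cleavage last), then cuts both ester C–O bonds to one acid 6 and a core diol 27.
2. The core ring is cut at C-7–C-8. The 2-methylcyclopentan-1-ol unit C-7(OH)–C-8(CH3) is the retron of a 5-exo ketyl–olefin closure of a 5-hexenal. O-7 and O-3, the two oxygens acylated in the target, stand 1,5, so the aldehyde is stored as the δ-lactol ring O–C-3–C-4–C-5–C-6–C-7.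
3. Forward, acid 6: four steps from cyclopentenone 1.
4. Forward, core: Rh-catalysed 1,4-addition to 5,6-dihydropyran-2-one (C-5), trans-hydroxymethylation (C-9), lactone to vinyl plus acid, thermodynamic relactonization (C-4), lactol, SmI2 closure (C-7, C-8), double esterification, deprotection, glycol cleavage.
5. Stereochemistry: C-5 from (R)-BINAP; C-9 and C-4 relayed from C-5 through two six-membered lactones; C-7 and C-8 from a chair-like transition state; the acyl stereocentre from enone 1 by exo alkylation.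

Key step: step 16

Remark: the target is treated as the open tetra-aldehyde as drawn; 1, 7 and 11 are taken as commercial; TBS = tert-butyldimethylsilyl, TBDPS = tert-butyldiphenylsilyl, TES = triethylsilyl.

**Step 1**
Reactants: 1 (3aR,6aR)-2,2-dimethyl-3a,6a-dihydro-4H-cyclopenta[d][1,3]dioxol-4-one
Product: 2 (3aR,6aR)-2,2-dimethyltetrahydro-4H-cyclopenta[d][1,3]dioxol-4-one
Conditions: H2 (1 atm), Pd/C, EtOAc, rt
Reagents that add atoms: none
Why: Catalytic hydrogenation should saturate the enone C=C without touching the acetonide or the ketone.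

**Step 2**
Reactants: 2
Product: 4 methyl 2-[(3aR,5S,6aR)-2,2-dimethyl-4-oxotetrahydro-4H-cyclopenta[d][1,3]dioxol-5-yl]acetate, via lithium enolate 3 (not isolated)
Conditions: LiN(SiMe3)2, THF, −78 °C; then BrCH2CO2Me, DMPU, −78 to −40 °C
Reagents that add atoms: methyl bromoacetate, COC(=O)CBr
Why: Kinetic enolate alkylation: deprotonation at the only α-CH2 and attack on the convex face, anti to the cis-fused dioxolane, should set the (5S) centre that becomes the acyl stereocentre.

**Step 3**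
Reactants: 4
Product: 5 methyl 2-[(3aS,4E,5S,6aR)-4-ethylidene-2,2-dimethyltetrahydro-4H-cyclopenta[d][1,3]dioxol-5-yl]acetate
Conditions: EtPPh3Br, KOtBu, THF, 0 °C to rt
Reagents that add atoms: ethyltriphenylphosphonium bromide, CC[P+](c1ccccc1)(c1ccccc1)c1ccccc1.[Br-]
Why: Wittig olefination of the ketone should install the exocyclic ethylidene, the (E) isomer (methyl on the side of C-5) being the one carried on.

**Step 4**
Reactants: 5
Product: 6 2-[(3aS,4E,5S,6aR)-4-ethylidene-2,2-dimethyltetrahydro-4H-cyclopenta[d][1,3]dioxol-5-yl]acetic acid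
Conditions: LiOH, THF/H2O, 0 °C to rt; then dilute HCl to pH 4
Reagents that add atoms: lithium hydroxide, [Li+].[OH-]
Why: Saponification of the methyl ester should leave the acetonide and the ethylidene untouched, and the stereocentre is β to the carboxyl and cannot epimerize.

**Step 5**
Reactants: 7 2-bromoprop-2-en-1-ol
Product: 8 (2-bromoallyloxy)(tert-butyl)dimethylsilane
Conditions: tBuMe2SiCl, imidazole, DMF, rt
Reagents that add atoms: tert-butyl(chloro)dimethylsilane, CC(C)(C)[Si](C)(C)Cl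
Why: Standard silylation of a primary allylic alcohol.

**Step 6**
Reactants: 8
Product: 10 2-[3-(TBS-oxy)prop-1-en-2-yl]-4,4,5,5-tetramethyl-1,3,2-dioxaborolane, via vinyllithium 9 (not isolated)
Conditions: tBuLi (2.1 equiv), Et2O, −78 °C; then iPrOB(pin), −78 °C to rt; aq. NH4Cl
Reagents that add atoms: 2-isopropoxy-4,4,5,5-tetramethyl-1,3,2-dioxaborolane, CC(C)OB1OC(C)(C)C(C)(C)O1
Why: Bromine–lithium exchange followed by borylation is the usual route to 1,1-disubstituted alkenyl pinacol boronates.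

**Step 7**
Reactants: 11 5,6-dihydro-2H-pyran-2-one; 10
Product: 12 (4R)-4-[3-(TBS-oxy)prop-1-en-2-yl]tetrahydro-2H-pyran-2-one
Conditions: [Rh(OH)((R)-BINAP)]2 (3 mol% Rh), dioxane/H2O (10:1), 40 °C
Reagents that add atoms: none
Why: Hayashi–Miyaura asymmetric 1,4-addition of an alkenylboronate to the unsaturated lactone should set C-5; the ligand is chosen by analogy with (S)-BINAP giving (S)-4-aryl lactones, so (R)-BINAP should give the (4R) lactone.

**Step 8**
Reactants: 12
Product: 15 (3R,4R)-3-[(TBDPS-oxy)methyl]-4-[3-(TBS-oxy)prop-1-en-2-yl]tetrahydro-2H-pyran-2-one, via lithium enolate 13 (not isolated), via hydroxymethyl lactone 14 (not isolated)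
Conditions: LiN(iPr)2, THF, −78 °C; CH2O (gas), −78 to −20 °C; aq. NH4Cl; crude, tBuPh2SiCl, imidazole, DMF, 0 °C
Reagents that add atoms: formaldehyde, C=O; tert-butyl(chloro)diphenylsilane, CC(C)(C)[Si](Cl)(c1ccccc1)c1ccccc1
Why: Aldol-type hydroxymethylation of the δ-lactone enolate should occur anti to the C-4 ring substituent and set C-9 trans to C-5, and immediate silylation should prevent dehydration to the α-methylene lactone.

**Step 9**
Reactants: 15
Product: 17 (3R,4S)-3-[(TBDPS-oxy)methyl]-4-[1-(TBS-oxy)-3-hydroxypropan-2-yl]tetrahydro-2H-pyran-2-one (both epimers at the propan-2-yl carbon), via B-alkyl-9-BBN adduct 16 (not isolated)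
Conditions: 9-BBN-H, THF, 0 °C to rt; then H2O2, aq. NaOAc, 0 °C
Reagents that add atoms: hydrogen peroxide, OO
Why: Anti-Markovnikov hydroboration–oxidation of the 1,1-disubstituted alkene should spare the lactone; the configuration formed at C-4 is irrelevant because it is erased in step 10.

**Step 10**
Reactants: 17
Product: 18 (3R,4S)-4-[1,3-bis(TBS-oxy)propan-2-yl]-3-[(TBDPS-oxy)methyl]tetrahydro-2H-pyran-2-one
Conditions: tBuMe2SiCl, imidazole, DMF, rt
Reagents that add atoms: tert-butyl(chloro)dimethylsilane, CC(C)(C)[Si](C)(C)Cl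
Why: Silylation makes the two arms on C-4 identical, so both epimers of 17 should converge on one compound.

**Step 11**
Reactants: 18
Product: 20 (3R,4R)-3-[1,3-bis(TBS-oxy)propan-2-yl]-4-[(TBDPS-oxy)methyl]hex-5-en-1-ol, via lactol 19 (not isolated)
Conditions: iBu2AlH, CH2Cl2, −78 °C; then crude lactol, Ph3P=CH2 (from Ph3PCH3Br, KN(SiMe3)2), THF, −78 to 0 °C
Reagents that add atoms: methyltriphenylphosphonium bromide, C[P+](c1ccccc1)(c1ccccc1)c1ccccc1.[Br-]
Why: Partial reduction of the lactone and Wittig methylenation of the lactol should turn the lactone carbonyl into the vinyl group and free the C-7 hydroxyl; a salt-free ylide at low temperature should avoid epimerization at C-9.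

**Step 12**
Reactants: 20
Product: 21 (3R,4R)-3-[1,3-bis(TBS-oxy)propan-2-yl]-4-[(TBDPS-oxy)methyl]hex-5-enoic acid
Conditions: TEMPO (cat.), PhI(OAc)2, MeCN/H2O (1:1), rt
Reagents that add atoms: water, O
Why: Nitroxyl-catalysed oxidation of the single primary alcohol to the carboxylic acid should tolerate the alkene and the silyl ethers.

**Step 13**
Reactants: 21
Product: 23 (4R,5S)-4-[(2R)-1-(TBDPS-oxy)but-3-en-2-yl]-5-(hydroxymethyl)tetrahydro-2H-pyran-2-one, via dihydroxy acid 22 (not isolated)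
Conditions: camphorsulfonic acid (cat.), MeOH/CH2Cl2, 0 °C; then TsOH (cat.), PhMe, 60 °C
Reagents that add atoms: none
Why: Acid should cleave the two primary TBS ethers selectively over the TBDPS ether, and the δ-lactones formed from either arm interconvert by translactonization through the free hydroxymethyl, so the equilibrium should favour the trans-4,5-diequatorial lactone and thereby set C-4 (thermodynamic desymmetrization).

**Step 14**
Reactants: 23
Product: 24 (4R,5R)-5-[(TBS-oxy)methyl]-4-[(2R)-1-(TBDPS-oxy)but-3-en-2-yl]tetrahydro-2H-pyran-2-one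
Conditions: tBuMe2SiCl, imidazole, DMAP (cat.), CH2Cl2, rt
Reagents that add atoms: tert-butyl(chloro)dimethylsilane, CC(C)(C)[Si](C)(C)Cl
Why: Silylation of the exocyclic hydroxyl freezes the C-4 configuration and marks C-11 as an arm that stays unacylated.

**Step 15**
Reactants: 24
Product: 25 (4R,5R)-5-[(TBS-oxy)methyl]-4-[(2R)-1-(TBDPS-oxy)but-3-en-2-yl]tetrahydro-2H-pyran-2-ol (anomers)
Conditions: iBu2AlH, CH2Cl2, −78 °C
Reagents that add atoms: none
Why: Partial reduction of a δ-lactone to the lactol at low temperature is standard.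

**Step 16**
Reactants: 25
Product: 27 (1R,2R,3S,4R)-4-[(2R)-1-(TBS-oxy)-3-hydroxypropan-2-yl]-3-[(TBDPS-oxy)methyl]-2-methylcyclopentan-1-ol, via hydroxy aldehyde 26 (not isolated)
Conditions: SmI2 (2.5 equiv), HMPA (10 equiv), tBuOH (2 equiv), THF, 0 °C to rt, 0.01 M
Reagents that add atoms: none
Why: Proposed new method: lactol 25 is in ring–chain equilibrium with hydroxy aldehyde 26 and only the open form accepts an electron from SmI2–HMPA, so irreversible ketyl formation at C-7 should drain the lactol; the closest known reaction type is the SmI2–HMPA ketyl–olefin cyclization of preformed 5-hexenals bearing unactivated alkenes, and SmI2–H2O reductions of lactones are understood to pass through the same lactol, aldehyde and ketyl stages. The ketyl carbon C-7 adds to the internal vinyl carbon C-8 in a 5-exo-trig closure that forms the cyclopentane, and the primary radical at C-10 is reduced by a second SmI2 and protonated by tBuOH to the methyl group. C-8 is set by the chair-like transition state in which the trans substituents on C-5 and C-9 are pseudo-equatorial and the alkene terminus points away from the C-9 arm, which puts the methyl trans to C-1. C-7 is set by the bulky HMPA-ligated O–Sm group, which stays anti to the alkene and ends trans to the methyl, so the all-trans ring should result. The step needs ring closure to outrun simple reduction and pinacol coupling of the ketyl, which HMPA and high dilution should secure, and the substrate holds no other group reducible under these conditions. Ring opening also frees the C-3 hydroxyl, so the product carries exactly the two hydroxyls that are to be acylated.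

**Step 17**
Reactants: 27; 6 (2.5 equiv)
Product: 28 bis-ester of 27 (at O-3 and O-7) with acid 6
Conditions: EDC·HCl, DMAP, CH2Cl2, 0 °C to rt
Reagents that add atoms: none
Why: Steglich esterification should acylate both the primary and the hindered secondary hydroxyl when the acid is in excess; the acid has no α-stereocentre to lose.

**Step 18**
Reactants: 28
Product: 30 bis[(1S,3S,4R,E)-2-ethylidene-3,4-dihydroxycyclopentyl]acetate of the core tetrol (O-3 and O-7 acylated; C-1 and C-11 hydroxyls free), via diol bis-acetonide 29 (not isolated)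
Conditions: HF·pyridine, THF/pyridine, 0 °C to rt; then AcOH/H2O (4:1), 40 °C
Reagents that add atoms: none
Why: Fluoride-mediated desilylation followed by mild acid hydrolysis of the two acetonides should keep the medium acidic throughout and so suppress 1,3-acyl migration.

**Step 19**
Reactants: 30
Product: 31 target CNP0192766.1
Conditions: NaIO4, THF/H2O, 0 °C
Reagents that add atoms: none
Why: Malaprade glycol cleavage of the two cis-1,2-diols should give, in each acyl unit, the (E)-enal and the 2-oxoethyl arm; the remaining hydroxyls are 1,3 or farther apart and are not cleaved.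

**Compound list**

1 | (3aR,6aR)-2,2-dimethyl-3a,6a-dihydro-4H-cyclopenta[d][1,3]dioxol-4-one | O=C1C=C[C@H]2OC(C)(C)O[C@@H]12 | starting material
2 | (3aR,6aR)-2,2-dimethyltetrahydro-4H-cyclopenta[d][1,3]dioxol-4-one | O=C1CC[C@H]2OC(C)(C)O[C@@H]12 | intermediate
3 | lithium enolate of 2 | [Li]OC1=CC[C@H]2OC(C)(C)O[C@@H]12 | intermediate
4 | methyl 2-[(3aR,5S,6aR)-2,2-dimethyl-4-oxotetrahydro-4H-cyclopenta[d][1,3]dioxol-5-yl]acetate | COC(=O)C[C@@H]1C[C@H]2OC(C)(C)O[C@H]2C1=O | intermediate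
5 | methyl 2-[(3aS,4E,5S,6aR)-4-ethylidene-2,2-dimethyltetrahydro-4H-cyclopenta[d][1,3]dioxol-5-yl]acetate | COC(=O)C[C@@H]1C[C@H]2OC(C)(C)O[C@H]2/C1=C/C | intermediate
6 | 2-[(3aS,4E,5S,6aR)-4-ethylidene-2,2-dimethyltetrahydro-4H-cyclopenta[d][1,3]dioxol-5-yl]acetic acid | OC(=O)C[C@@H]1C[C@H]2OC(C)(C)O[C@H]2/C1=C/C | intermediate
7 | 2-bromoprop-2-en-1-ol | OCC(Br)=C | starting material
8 | (2-bromoallyloxy)(tert-butyl)dimethylsilane | C=C(Br)CO[Si](C)(C)C(C)(C)C | intermediate
9 | [3-(TBS-oxy)prop-1-en-2-yl]lithium | [Li]C(=C)CO[Si](C)(C)C(C)(C)C | intermediate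
10 | 2-[3-(TBS-oxy)prop-1-en-2-yl]-4,4,5,5-tetramethyl-1,3,2-dioxaborolane | C=C(CO[Si](C)(C)C(C)(C)C)B1OC(C)(C)C(C)(C)O1 | intermediate
11 | 5,6-dihydro-2H-pyran-2-one | O=C1C=CCCO1 | starting material
12 | (4R)-4-[3-(TBS-oxy)prop-1-en-2-yl]tetrahydro-2H-pyran-2-one | O=C1C[C@H](C(=C)CO[Si](C)(C)C(C)(C)C)CCO1 | intermediate
13 | lithium enolate of 12 | [Li]OC1=C[C@H](C(=C)CO[Si](C)(C)C(C)(C)C)CCO1 | intermediate
14 | (3R,4R)-3-(hydroxymethyl)-4-[3-(TBS-oxy)prop-1-en-2-yl]tetrahydro-2H-pyran-2-one | O=C1[C@@H](CO)[C@H](C(=C)CO[Si](C)(C)C(C)(C)C)CCO1 | intermediate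
15 | (3R,4R)-3-[(TBDPS-oxy)methyl]-4-[3-(TBS-oxy)prop-1-en-2-yl]tetrahydro-2H-pyran-2-one | O=C1[C@@H](CO[Si](c2ccccc2)(c2ccccc2)C(C)(C)C)[C@H](C(=C)CO[Si](C)(C)C(C)(C)C)CCO1 | intermediate
16 | B-alkyl-9-borabicyclo[3.3.1]nonane adduct of 15 | O=C1[C@@H](CO[Si](c2ccccc2)(c2ccccc2)C(C)(C)C)[C@H](C(CB2C3CCCC2CCC3)CO[Si](C)(C)C(C)(C)C)CCO1 | intermediate
17 | (3R,4S)-3-[(TBDPS-oxy)methyl]-4-[1-(TBS-oxy)-3-hydroxypropan-2-yl]tetrahydro-2H-pyran-2-one, epimers at the propan-2-yl carbon | O=C1[C@@H](CO[Si](c2ccccc2)(c2ccccc2)C(C)(C)C)[C@H](C(CO)CO[Si](C)(C)C(C)(C)C)CCO1 | intermediate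
18 | (3R,4S)-4-[1,3-bis(TBS-oxy)propan-2-yl]-3-[(TBDPS-oxy)methyl]tetrahydro-2H-pyran-2-one | O=C1[C@@H](CO[Si](c2ccccc2)(c2ccccc2)C(C)(C)C)[C@H](C(CO[Si](C)(C)C(C)(C)C)CO[Si](C)(C)C(C)(C)C)CCO1 | intermediate
19 | (3R,4S)-4-[1,3-bis(TBS-oxy)propan-2-yl]-3-[(TBDPS-oxy)methyl]tetrahydro-2H-pyran-2-ol, anomers | OC1[C@@H](CO[Si](c2ccccc2)(c2ccccc2)C(C)(C)C)[C@H](C(CO[Si](C)(C)C(C)(C)C)CO[Si](C)(C)C(C)(C)C)CCO1 | intermediate
20 | (3R,4R)-3-[1,3-bis(TBS-oxy)propan-2-yl]-4-[(TBDPS-oxy)methyl]hex-5-en-1-ol | C=C[C@@H](CO[Si](c1ccccc1)(c1ccccc1)C(C)(C)C)[C@H](C(CO[Si](C)(C)C(C)(C)C)CO[Si](C)(C)C(C)(C)C)CCO | intermediate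
21 | (3R,4R)-3-[1,3-bis(TBS-oxy)propan-2-yl]-4-[(TBDPS-oxy)methyl]hex-5-enoic acid | C=C[C@@H](CO[Si](c1ccccc1)(c1ccccc1)C(C)(C)C)[C@H](C(CO[Si](C)(C)C(C)(C)C)CO[Si](C)(C)C(C)(C)C)CC(=O)O | intermediate
22 | (3R,4R)-3-(1,3-dihydroxypropan-2-yl)-4-[(TBDPS-oxy)methyl]hex-5-enoic acid | C=C[C@@H](CO[Si](c1ccccc1)(c1ccccc1)C(C)(C)C)[C@H](C(CO)CO)CC(=O)O | intermediate
23 | (4R,5S)-4-[(2R)-1-(TBDPS-oxy)but-3-en-2-yl]-5-(hydroxymethyl)tetrahydro-2H-pyran-2-one | O=C1C[C@H]([C@H](CO[Si](c2ccccc2)(c2ccccc2)C(C)(C)C)C=C)[C@@H](CO)CO1 | intermediate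
24 | (4R,5R)-5-[(TBS-oxy)methyl]-4-[(2R)-1-(TBDPS-oxy)but-3-en-2-yl]tetrahydro-2H-pyran-2-one | O=C1C[C@H]([C@H](CO[Si](c2ccccc2)(c2ccccc2)C(C)(C)C)C=C)[C@@H](CO[Si](C)(C)C(C)(C)C)CO1 | intermediate
25 | (4R,5R)-5-[(TBS-oxy)methyl]-4-[(2R)-1-(TBDPS-oxy)but-3-en-2-yl]tetrahydro-2H-pyran-2-ol, anomers | OC1C[C@H]([C@H](CO[Si](c2ccccc2)(c2ccccc2)C(C)(C)C)C=C)[C@@H](CO[Si](C)(C)C(C)(C)C)CO1 | intermediate
26 | (3R,4R)-3-[(2R)-1-(TBS-oxy)-3-hydroxypropan-2-yl]-4-[(TBDPS-oxy)methyl]hex-5-enal | O=CC[C@H]([C@H](CO[Si](c1ccccc1)(c1ccccc1)C(C)(C)C)C=C)[C@@H](CO[Si](C)(C)C(C)(C)C)CO | intermediate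
27 | (1R,2R,3S,4R)-4-[(2R)-1-(TBS-oxy)-3-hydroxypropan-2-yl]-3-[(TBDPS-oxy)methyl]-2-methylcyclopentan-1-ol | OC[C@H](CO[Si](C)(C)C(C)(C)C)[C@@H]1C[C@@H](O)[C@H](C)[C@H]1CO[Si](c1ccccc1)(c1ccccc1)C(C)(C)C | intermediate
28 | bis-ester of 27 with acid 6 (acyl on O-3 and O-7; TBS on O-11, TBDPS on O-1) | O=C(C[C@@H]1C[C@H]2OC(C)(C)O[C@H]2/C1=C/C)OC[C@H](CO[Si](C)(C)C(C)(C)C)[C@@H]1C[C@@H](OC(=O)C[C@@H]2C[C@H]3OC(C)(C)O[C@H]3/C2=C/C)[C@H](C)[C@H]1CO[Si](c1ccccc1)(c1ccccc1)C(C)(C)C | intermediate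
29 | desilylated bis-ester (both acetonides intact; C-1 and C-11 hydroxyls free) | O=C(C[C@@H]1C[C@H]2OC(C)(C)O[C@H]2/C1=C/C)OC[C@H](CO)[C@@H]1C[C@@H](OC(=O)C[C@@H]2C[C@H]3OC(C)(C)O[C@H]3/C2=C/C)[C@H](C)[C@H]1CO | intermediate
30 | bis-ester hexaol (two cis-cyclopentane-1,2-diols; C-1 and C-11 hydroxyls free) | O=C(C[C@@H]1C[C@@H](O)[C@@H](O)/C1=C/C)OC[C@H](CO)[C@@H]1C[C@@H](OC(=O)C[C@@H]2C[C@@H](O)[C@@H](O)/C2=C/C)[C@H](C)[C@H]1CO | intermediate
31 | CNP0192766.1 | C/C=C(/C=O)[C@@H](CC=O)CC(=O)OC[C@H](CO)[C@@H]1C[C@@H](OC(=O)C[C@H](CC=O)/C(C=O)=C\C)[C@H](C)[C@H]1CO | target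

**Step count and risks**

Total step count: 19. Longest linear sequence: 15 steps (steps 5 to 19, from 7).

Steps most likely to fail:

1. Step 16 (proposed new method). The lactol may open too slowly, or the ketyl may be reduced to the open-chain 1,5-diol or dimerize before it closes the ring. Fallback with known chemistry, setting out from lactone 24: ring opening with MeNH(OMe)·HCl and iPrMgCl should give the hydroxy N-methoxy-N-methylamide F1. Silylation with Et3SiCl and imidazole should give its TES ether F2. Reduction with iBu2AlH at −78 °C should give the free aldehyde F3. The classical SmI2–HMPA–tBuOH ketyl–olefin cyclization of this preformed 5-hexenal should give the TES-protected cyclopentanol F4. Selective cleavage of the primary TES ether with pyridinium p-toluenesulfonate in MeOH comes back to the route at 27.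

2. Step 13. The thermodynamic bias between the two diastereotopic hydroxymethyl arms may be too small, or the translactonization too slow, so that C-4 is set with poor selectivity. Fallback by kinetic, protecting-group differentiation, setting out from 17: the C-4 epimers are separated by chromatography. The epimer whose free hydroxymethyl is the arm destined for the ring is capped with Et3SiCl to give the TES ether lactone F5. iBu2AlH reduction and Wittig methylenation, as in step 11, should give the alkenol F6. TEMPO/PhI(OAc)2 oxidation should give the acid F7. Pyridinium p-toluenesulfonate in MeOH should cleave only the TES ether, and the hydroxy acid then lactonizes through that one arm, which comes back to the route at 24 without passing through 23.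

3. Step 3. The ylide may give the wrong alkene geometry, epimerize C-5, or trigger β-elimination of the acetonide oxygen next to the ketone. Fallback by Peterson olefination, setting out from 4: CeCl3-mediated addition of 1-(trimethylsilyl)ethyllithium to the ketone should give the β-hydroxysilane F8. Its separated diastereomers are eliminated stereospecifically, with KH for syn elimination or BF3·OEt2 for anti elimination, chosen so that each delivers the (E)-ethylidene compound, which comes back to the route at 5.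

**Further compounds**

F1 | step 16 | (3R,4R)-3-[(2R)-1-(TBS-oxy)-3-hydroxypropan-2-yl]-4-[(TBDPS-oxy)methyl]-N-methoxy-N-methylhex-5-enamide | CON(C)C(=O)C[C@H]([C@H](CO[Si](c1ccccc1)(c1ccccc1)C(C)(C)C)C=C)[C@@H](CO[Si](C)(C)C(C)(C)C)CO
F2 | step 16 | TES ether of F1 | CON(C)C(=O)C[C@H]([C@H](CO[Si](c1ccccc1)(c1ccccc1)C(C)(C)C)C=C)[C@@H](CO[Si](C)(C)C(C)(C)C)CO[Si](CC)(CC)CC
F3 | step 16 | (3R,4R)-3-[1-(TBS-oxy)-3-(TES-oxy)propan-2-yl]-4-[(TBDPS-oxy)methyl]hex-5-enal | O=CC[C@H]([C@H](CO[Si](c1ccccc1)(c1ccccc1)C(C)(C)C)C=C)[C@@H](CO[Si](C)(C)C(C)(C)C)CO[Si](CC)(CC)CC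
F4 | step 16 | TES ether of 27 at the primary hydroxyl | CC[Si](CC)(CC)OC[C@H](CO[Si](C)(C)C(C)(C)C)[C@@H]1C[C@@H](O)[C@H](C)[C@H]1CO[Si](c1ccccc1)(c1ccccc1)C(C)(C)C
F5 | step 13 | TES ether of the matching C-4 epimer of 17 | O=C1[C@@H](CO[Si](c2ccccc2)(c2ccccc2)C(C)(C)C)[C@H]([C@H](CO[Si](CC)(CC)CC)CO[Si](C)(C)C(C)(C)C)CCO1
F6 | step 13 | (3R,4R)-3-[1-(TBS-oxy)-3-(TES-oxy)propan-2-yl]-4-[(TBDPS-oxy)methyl]hex-5-en-1-ol | C=C[C@@H](CO[Si](c1ccccc1)(c1ccccc1)C(C)(C)C)[C@H]([C@H](CO[Si](CC)(CC)CC)CO[Si](C)(C)C(C)(C)C)CCO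
F7 | step 13 | (3R,4R)-3-[1-(TBS-oxy)-3-(TES-oxy)propan-2-yl]-4-[(TBDPS-oxy)methyl]hex-5-enoic acid | C=C[C@@H](CO[Si](c1ccccc1)(c1ccccc1)C(C)(C)C)[C@H]([C@H](CO[Si](CC)(CC)CC)CO[Si](C)(C)C(C)(C)C)CC(=O)O
F8 | step 3 | methyl 2-[(3aR,5S,6aR)-4-hydroxy-2,2-dimethyl-4-[1-(trimethylsilyl)ethyl]tetrahydro-4H-cyclopenta[d][1,3]dioxol-5-yl]acetate | COC(=O)C[C@@H]1C[C@H]2OC(C)(C)O[C@H]2C1(O)C(C)[Si](C)(C)C
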